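**Retrosynthetic overview**
- Ring A (C1 aryloxy, C2 isopropyl, C3 H, C4 OMe, C5 Me, C6 H) has its two oxygens para, and its ether carbon C1 sits between the isopropyl carbon C2 and the unsubstituted C6. It can therefore be read as an aromatised 4-aryloxy-3-isopropyl-6-methylcyclohex-2-enone.
- Key disconnection: C1–C6 (Michael) and C2–C3 (aldol condensation), leading to the α-aryloxy isopropyl ketone 13 and 3-methylbut-3-en-2-one 14. The diaryl ether oxygen is thus set by a simple phenol O-alkylation with 1-bromo-3-methylbutan-2-one, not by an aryl–oxygen coupling.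
- Ring B comes from carvacrol. Its two further oxygens are introduced by two formylation/Baeyer–Villiger cycles, with a benzyl group keeping the catechol oxygens apart.
- Ring order: ring B (present from the start), then the carbocycle of ring A closed in step 8, aromatised in step 9, O-methylated and debenzylated.

Key step: step 8

Remark: the target has no stereocentre and is achiral, so it is made as the single compound shown. The sp3 centres in 15–18 are formed without control and vanish on aromatisation.

**Route**

Step 1
Reactants: 1 carvacrol (5-isopropyl-2-methylphenol)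
Product: 2 4-isopropyl-2-methoxy-1-methylbenzene (carvacrol methyl ether)
Conditions: MeI, K2CO3, acetone, reflux
Reagents that add atoms: iodomethane, CI
Why: Williamson O-methylation of the phenoxide by SN2 on iodomethane should install the ring-B methoxy group cleanly.

Step 2
Reactants: 2 4-isopropyl-2-methoxy-1-methylbenzene
Product: 4 2-isopropyl-4-methoxy-5-methylbenzaldehyde, via aryl chloro ether 3 (not isolated)
Conditions: Cl2CHOMe, TiCl4, CH2Cl2, 0 °C; then ice-water
Reagents that add atoms: dichloromethyl methyl ether, COC(Cl)Cl; water, O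
Why: Rieche formylation (electrophilic aromatic substitution) should go para to the methoxy group, since the ortho site is wedged between OMe and isopropyl, and aqueous work-up hydrolyses chloro ether 3 to the aldehyde.

Step 3
Reactants: 4 2-isopropyl-4-methoxy-5-methylbenzaldehyde
Product: 6 2-isopropyl-4-methoxy-5-methylphenol, via aryl formate 5 (not isolated)
Conditions: mCPBA, CH2Cl2, 0 °C to rt; aq. NaHCO3/Na2S2O3 wash; then K2CO3 (cat.), MeOH, rt
Reagents that add atoms: 3-chloroperoxybenzoic acid, OOC(=O)c1cccc(Cl)c1
Why: Baeyer–Villiger (Dakin-type) oxidation in which the electron-rich p-methoxyaryl group should migrate in preference to hydride, and base-catalysed methanolysis of formate 5 frees the phenol.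

Step 4
Reactants: 6 2-isopropyl-4-methoxy-5-methylphenol
Product: 8 2-hydroxy-3-isopropyl-5-methoxy-6-methylbenzaldehyde, via salicyl alcohol 7 (not isolated)
Conditions: MgCl2, Et3N, (CH2O)n, MeCN, reflux; aq. HCl work-up
Reagents that add atoms: formaldehyde (as paraformaldehyde), C=O
Why: Magnesium phenoxide-directed ortho-formylation (Casnati–Skattebøl) should deliver formaldehyde to the only free ortho position, and the hydroxymethyl intermediate 7 is oxidised in situ by hydride transfer to a second formaldehyde.

Step 5
Reactants: 8 2-hydroxy-3-isopropyl-5-methoxy-6-methylbenzaldehyde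
Product: 9 2-(benzyloxy)-3-isopropyl-5-methoxy-6-methylbenzaldehyde
Conditions: BnBr, K2CO3, DMF, 50 °C
Reagents that add atoms: benzyl bromide, BrCc1ccccc1
Why: Williamson benzylation of the salicylaldehyde phenoxide in a polar aprotic solvent should protect the oxygen that becomes the free OH of the target.

Step 6
Reactants: 9 2-(benzyloxy)-3-isopropyl-5-methoxy-6-methylbenzaldehyde
Product: 11 2-(benzyloxy)-3-isopropyl-5-methoxy-6-methylphenol, via aryl formate 10 (not isolated)
Conditions: mCPBA, NaHCO3, CH2Cl2, rt; aqueous wash; then K2CO3 (cat.), MeOH, rt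
Reagents that add atoms: 3-chloroperoxybenzoic acid, OOC(=O)c1cccc(Cl)c1
Why: Baeyer–Villiger oxidation in which the ortho-benzyloxy group should favour aryl migration, and methanolysis of formate 10 gives the phenol at the position fixed by the formylation, between OBn and methyl.

Step 7
Reactants: 11 2-(benzyloxy)-3-isopropyl-5-methoxy-6-methylphenol; 12 1-bromo-3-methylbutan-2-one
Product: 13 1-[2-(benzyloxy)-3-isopropyl-5-methoxy-6-methylphenoxy]-3-methylbutan-2-one
Conditions: K2CO3, acetone, 50 °C
Reagents that add atoms: none
Why: SN2 O-alkylation of the phenoxide by the activated primary α-bromo ketone (Williamson ether synthesis) should form the O–CH2 bond that later becomes the diaryl ether O–C1 bond.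

Step 8
Reactants: 13 1-[2-(benzyloxy)-3-isopropyl-5-methoxy-6-methylphenoxy]-3-methylbutan-2-one; 14 3-methylbut-3-en-2-one
Product: 17 4-[2-(benzyloxy)-3-isopropyl-5-methoxy-6-methylphenoxy]-3-isopropyl-6-methylcyclohex-2-en-1-one (mixture of diastereomers), via 1,5-diketone Michael adduct 15 (not isolated), via ketol 16 (not isolated)
Conditions: KOtBu (0.2 equiv), t-BuOH–THF, 0 °C, slow addition of 14 (1.5 equiv); then KOH (0.5 equiv), MeOH, 60 °C
Reagents that add atoms: none
Why: Catalytic tert-butoxide reversibly forms the enolate at the aryloxy-bearing CH2 of 13, which adds to the unsubstituted alkene terminus of 14 (Michael addition) to give 1,5-diketone 15 and so makes the C1–C6 bond of ring A. Hydroxide then enolises the acetyl methyl group, whose carbon attacks the isopropyl ketone carbonyl in a 6-(enolendo)-exo-trig aldol closure to ketol 16, and E1cB loss of water gives enone 17 with the C2–C3 bond in place; the sequence is a Robinson annulation, the closest known reaction type. No stereocentre needs control, because the two sp3 ring carbons of 17 form as a mixture and both become sp2 in step 9. The Michael stage needs enolisation at OCH2 and not at the isopropyl methine; the aryloxy oxygen acidifies the CH2 and the donor carbon there is secondary, whereas the methine is less acidic and would have to form a quaternary centre. The aldol stage needs the acetyl-methyl closure to win; the alternative six-ring aldol (isopropyl methine onto the acetyl carbonyl) gives a ketol with a quaternary α-carbon that cannot dehydrate, so it reverts and the material should drain through the one ketol that can eliminate. The aryloxy group is α to the ketone in 15 and γ to the carbonyl in 17, positions from which it cannot leave by β-elimination.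

Step 9
Reactants: 17 4-[2-(benzyloxy)-3-isopropyl-5-methoxy-6-methylphenoxy]-3-isopropyl-6-methylcyclohex-2-en-1-one
Product: 19 4-[2-(benzyloxy)-3-isopropyl-5-methoxy-6-methylphenoxy]-5-isopropyl-2-methylphenol, via cyclohexa-2,5-dienone tautomer 18 (not isolated)
Conditions: Pd(TFA)2 (5 mol%), 2-(dimethylamino)pyridine (10 mol%), TsOH·H2O (20 mol%), O2 (1 atm), DMSO, 80 °C
Reagents that add atoms: none
Why: Pd(II)-catalysed aerobic dehydrogenation of a cyclohexenone, by α'-palladation and β-hydride elimination, should give dienone 18, which tautomerises to the phenol, while the non-nucleophilic medium avoids exchange of the γ-aryloxy group that acidic methanol could cause.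

Step 10
Reactants: 19 4-[2-(benzyloxy)-3-isopropyl-5-methoxy-6-methylphenoxy]-5-isopropyl-2-methylphenol
Product: 20 2-(benzyloxy)-1-isopropyl-3-(2-isopropyl-4-methoxy-5-methylphenoxy)-5-methoxy-4-methylbenzene
Conditions: MeI, K2CO3, acetone, reflux
Reagents that add atoms: iodomethane, CI
Why: Williamson O-methylation of the only free, unhindered phenol should install the ring-A methoxy group at C4.

Step 11
Reactants: 20 2-(benzyloxy)-1-isopropyl-3-(2-isopropyl-4-methoxy-5-methylphenoxy)-5-methoxy-4-methylbenzene
Product: 21 6-isopropyl-2-(2-isopropyl-4-methoxy-5-methylphenoxy)-4-methoxy-3-methylphenol (target)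
Conditions: H2 (1 atm), 10% Pd/C, EtOAc–EtOH, rt
Reagents that add atoms: none
Why: Catalytic hydrogenolysis of the benzyl aryl ether should free the ring-B phenol, while the diaryl ether and methyl ethers are inert under these conditions.

**Compound list**
1 | carvacrol (5-isopropyl-2-methylphenol) | Cc1ccc(C(C)C)cc1O | starting material
2 | 4-isopropyl-2-methoxy-1-methylbenzene | COc1cc(C(C)C)ccc1C | intermediate
3 | 1-[chloro(methoxy)methyl]-2-isopropyl-4-methoxy-5-methylbenzene (racemic, not isolated) | COC(Cl)c1cc(C)c(OC)cc1C(C)C | intermediate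
4 | 2-isopropyl-4-methoxy-5-methylbenzaldehyde | O=Cc1cc(C)c(OC)cc1C(C)C | intermediate
5 | 2-isopropyl-4-methoxy-5-methylphenyl formate (not isolated) | O=COc1cc(C)c(OC)cc1C(C)C | intermediate
6 | 2-isopropyl-4-methoxy-5-methylphenol | COc1cc(C(C)C)c(O)cc1C | intermediate
7 | 2-(hydroxymethyl)-6-isopropyl-4-methoxy-3-methylphenol (as magnesium salt, not isolated) | COc1cc(C(C)C)c(O)c(CO)c1C | intermediate
8 | 2-hydroxy-3-isopropyl-5-methoxy-6-methylbenzaldehyde | COc1cc(C(C)C)c(O)c(C=O)c1C | intermediate
9 | 2-(benzyloxy)-3-isopropyl-5-methoxy-6-methylbenzaldehyde | COc1cc(C(C)C)c(OCc2ccccc2)c(C=O)c1C | intermediate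
10 | 2-(benzyloxy)-3-isopropyl-5-methoxy-6-methylphenyl formate (not isolated) | COc1cc(C(C)C)c(OCc2ccccc2)c(OC=O)c1C | intermediate
11 | 2-(benzyloxy)-3-isopropyl-5-methoxy-6-methylphenol | COc1cc(C(C)C)c(OCc2ccccc2)c(O)c1C | intermediate
12 | 1-bromo-3-methylbutan-2-one | CC(C)C(=O)CBr | starting material
13 | 1-[2-(benzyloxy)-3-isopropyl-5-methoxy-6-methylphenoxy]-3-methylbutan-2-one | CC(C)C(=O)COc1c(C)c(OC)cc(C(C)C)c1OCc1ccccc1 | intermediate
14 | 3-methylbut-3-en-2-one | CC(=O)C(C)=C | starting material
15 | 5-[2-(benzyloxy)-3-isopropyl-5-methoxy-6-methylphenoxy]-3,7-dimethyloctane-2,6-dione (diastereomer mixture, not isolated) | CC(C)C(=O)C(CC(C)C(C)=O)Oc1c(C)c(OC)cc(C(C)C)c1OCc1ccccc1 | intermediate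
16 | 4-[2-(benzyloxy)-3-isopropyl-5-methoxy-6-methylphenoxy]-3-hydroxy-3-isopropyl-6-methylcyclohexan-1-one (diastereomer mixture, not isolated) | CC1CC(Oc2c(C)c(OC)cc(C(C)C)c2OCc2ccccc2)C(O)(C(C)C)CC1=O | intermediate
17 | 4-[2-(benzyloxy)-3-isopropyl-5-methoxy-6-methylphenoxy]-3-isopropyl-6-methylcyclohex-2-en-1-one (diastereomer mixture) | CC1CC(Oc2c(C)c(OC)cc(C(C)C)c2OCc2ccccc2)C(C(C)C)=CC1=O | intermediate
18 | 4-[2-(benzyloxy)-3-isopropyl-5-methoxy-6-methylphenoxy]-5-isopropyl-2-methylcyclohexa-2,5-dien-1-one (racemic, not isolated) | CC1=CC(Oc2c(C)c(OC)cc(C(C)C)c2OCc2ccccc2)C(C(C)C)=CC1=O | intermediate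
19 | 4-[2-(benzyloxy)-3-isopropyl-5-methoxy-6-methylphenoxy]-5-isopropyl-2-methylphenol | Cc1cc(Oc2c(C)c(OC)cc(C(C)C)c2OCc2ccccc2)c(C(C)C)cc1O | intermediate
20 | 2-(benzyloxy)-1-isopropyl-3-(2-isopropyl-4-methoxy-5-methylphenoxy)-5-methoxy-4-methylbenzene | COc1cc(C(C)C)c(Oc2c(C)c(OC)cc(C(C)C)c2OCc2ccccc2)cc1C | intermediate
21 | 6-isopropyl-2-(2-isopropyl-4-methoxy-5-methylphenoxy)-4-methoxy-3-methylphenol | COc1cc(C(C)C)c(Oc2c(C)c(OC)cc(C(C)C)c2O)cc1C | target

**Totals**
Total step count: 11. Longest linear sequence: 11 steps (carvacrol 1 to target 21).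

**Steps most likely to fail**

1. Step 8 (Robinson annulation). Base-induced polymerisation of the enone or repeated Michael addition may outrun the single conjugate addition, and closure onto the hindered isopropyl ketone may be slow. Fallback: the fallback sets out from 13, which is converted with TMSOTf and Et3N in CH2Cl2 at 0 °C into (Z)-1-[2-(benzyloxy)-3-isopropyl-5-methoxy-6-methylphenoxy]-3-methyl-2-(trimethylsilyloxy)but-1-ene F1. A Mukaiyama–Michael addition of F1 to 14 (TiCl4, CH2Cl2, −78 °C, aqueous work-up) should then give the 1,5-diketone 15 without any free enolate, and here it is isolated. The route is rejoined at 15, which is closed to 17 with KOH in MeOH as in the second stage of step 8.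

2. Step 9 (aromatisation). Acid-promoted loss of the ring-B phenol from the γ-position (a redox-neutral aromatisation) or slow palladation at the fully substituted α'-carbon may compete with dehydrogenation. Fallback: the fallback sets out from 17, which is deprotonated at the α'-carbon with LDA in THF at −78 °C and trapped with PhSeCl to give 4-[2-(benzyloxy)-3-isopropyl-5-methoxy-6-methylphenoxy]-3-isopropyl-6-methyl-6-(phenylselanyl)cyclohex-2-en-1-one F2. Oxidation with H2O2 and pyridine in CH2Cl2 at 0 °C to rt should then cause selenoxide syn-elimination under near-neutral conditions to dienone 18, which tautomerises. The route is rejoined at 19.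

3. Step 6 (Baeyer–Villiger on the 2,6-disubstituted aldehyde). Hydride migration to the carboxylic acid, or peracid attack on the electron-rich ring, may compete with aryl migration. Fallback: the fallback sets out from 6 and bypasses steps 4 to 6. Ortho-bromination with NBS in MeCN at 0 °C should give 2-bromo-6-isopropyl-4-methoxy-3-methylphenol F3, and benzylation (BnBr, K2CO3, DMF) gives 2-(benzyloxy)-3-bromo-1-isopropyl-5-methoxy-4-methylbenzene F4. Bromine–lithium exchange (n-BuLi, THF, −78 °C), trapping with B(OMe)3 and oxidation with H2O2/NaOH should then convert the C–Br bond into C–OH. The route is rejoined at 11.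

**Further compounds**
F1 | step 8 | (Z)-1-[2-(benzyloxy)-3-isopropyl-5-methoxy-6-methylphenoxy]-3-methyl-2-(trimethylsilyloxy)but-1-ene | CC(C)/C(O[Si](C)(C)C)=C/Oc1c(C)c(OC)cc(C(C)C)c1OCc1ccccc1
F2 | step 9 | 4-[2-(benzyloxy)-3-isopropyl-5-methoxy-6-methylphenoxy]-3-isopropyl-6-methyl-6-(phenylselanyl)cyclohex-2-en-1-one (diastereomer mixture) | CC1([Se]c2ccccc2)CC(Oc2c(C)c(OC)cc(C(C)C)c2OCc2ccccc2)C(C(C)C)=CC1=O
F3 | step 6 | 2-bromo-6-isopropyl-4-methoxy-3-methylphenol | COc1cc(C(C)C)c(O)c(Br)c1C
F4 | step 6 | 2-(benzyloxy)-3-bromo-1-isopropyl-5-methoxy-4-methylbenzene | COc1cc(C(C)C)c(OCc2ccccc2)c(Br)c1C
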